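**Plan**

Numbering: C1 = oxirane carbon carrying C7H2OBz, C2 = CH–OBz (O2), C3 = CH–OH (O3), C4=C5, C6 = oxirane CH.
Retrosynthesis: cut the two benzoate C–O bonds and the oxirane (back to a C1=C6 olefin with free O2–H), re-close O3 onto C6, then cut C1–C6 and C2–C3 in a retro-[4+2] to furan and an (E)-3-(benzoyloxy)acryloyl imide.
Enabling feature: O2 and O3 are cis and C4=C5 sits between the oxygen-bearing C3 and C6, so the carbocycle is a latent 7-oxabicyclo[2.2.1]heptene bridged by O3 from C3 to C6, with O2 exo and C7 endo on C1.
Forward: the dienophile is made in two steps; the Diels–Alder reaction closes the carbocycle as the bicycle; methanolysis and base open the oxygen bridge to the cis-dienediol ester; O3 is silylated, the ester reduced, the oxirane closed on C1=C6; dibenzoylation and desilylation finish.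
Stereochemistry: C2 and C3 come from the copper bis(oxazoline)-catalysed endo cycloaddition (the E olefin puts O2 exo, cis to the bridge oxygen that becomes O3); C1 and C6 come from delivery of the oxirane oxygen by the O2 hydroxyl.

Key step: step 3

Assumption: the facial sense known for acryloyl oxazolidinones bound to the (S,S)-tert-butyl-bis(oxazoline) complex of divalent copper is taken to hold for the β-benzoyloxy dienophile; should it prove reversed, the (R,R) ligand is used and nothing else changes.

Step 1
Reactants: 1 propiolic acid; 2 2-oxazolidinone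
Product: 3 3-propioloyl-1,3-oxazolidin-2-one
Conditions: DCC (1.1 equiv), DMAP (5 mol%), CH2Cl2, −10 → 0 °C
Reagents that add atoms: none
Why: Steglich-type carbodiimide coupling, in which DCC activates the acid and DMAP passes the propioloyl group to the weakly nucleophilic carbamate nitrogen, the low temperature and the small amount of DMAP keeping amine addition to the alkyne in check.

Step 2
Reactants: 3 3-propioloyl-1,3-oxazolidin-2-one; 4 benzoic acid
Product: 5 (E)-3-oxo-3-(2-oxo-1,3-oxazolidin-3-yl)prop-1-en-1-yl benzoate
Conditions: N-methylmorpholine (10 mol%), MeCN, 0 °C → rt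
Reagents that add atoms: none
Why: Amine-catalysed conjugate (oxa-Michael type) addition of a carboxylic acid to an electron-poor alkyne, in which the tertiary amine adds to the ynimide, benzoate replaces it by addition–elimination, and the reversible sequence should settle on the more stable E enol ester.

Step 3
Reactants: 5 (E)-3-oxo-3-(2-oxo-1,3-oxazolidin-3-yl)prop-1-en-1-yl benzoate; 6 furan
Product: 7 (1S,2R,3S,4R)-2-[(2-oxo-1,3-oxazolidin-3-yl)carbonyl]-7-oxabicyclo[2.2.1]hept-5-en-3-yl benzoate (imide endo; benzoate exo)
Conditions: [Cu((S,S)-t-Bu-box)](SbF6)2 (10 mol%; (S,S)-t-Bu-box = 2,2'-(propane-2,2-diyl)bis[(4S)-4-tert-butyl-4,5-dihydrooxazole]; pre-formed from CuCl2, the ligand and AgSbF6), furan (10 equiv), CH2Cl2, −78 → −40 °C; cold filtration through silica, recrystallisation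
Reagents that add atoms: none
Why: The imide chelates divalent copper through both carbonyl oxygens in the s-cis form, which lowers the LUMO of the enol ester, and furan adds across Cα/Cβ in a concerted, asynchronous, suprafacial [4+2] cycloaddition that forms C1–C6 and C2–C3. The closest known reactions are the copper bis(oxazoline)-catalysed Diels–Alder additions of furan to acryloyl oxazolidinone and of β-substituted acryloyl oxazolidinones to cyclic dienes. The six-membered carbocycle closes in this single intermolecular cycloaddition event (both bonds in one step, no separate cyclisation), the furan oxygen ending as the one-atom bridge between C3 and C6. C1 and C2 are set by the catalyst, whose tert-butyl group next to the bound olefin shields the α-Si face so that furan bonds to the α-Re face, and by the E geometry, which is carried over and puts C7 and O2 trans; C3 and C6 are set by the endo orientation of the chelated imide, which leaves the benzoate exo, on the side of the bridge oxygen. The step needs endo selectivity and a single dienophile face under kinetic control: the rigid square-planar chelate secures the face, secondary overlap of the activated imide secures endo, and low temperature with a cold quench keeps the reversible furan adduct from drifting to the exo isomer, any residue of which is removed by crystallisation.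

Step 4
Reactants: 7 (1S,2R,3S,4R)-2-[(2-oxo-1,3-oxazolidin-3-yl)carbonyl]-7-oxabicyclo[2.2.1]hept-5-en-3-yl benzoate
Product: 9 methyl (1S,2S,3S,4R)-3-hydroxy-7-oxabicyclo[2.2.1]hept-5-ene-2-carboxylate (endo ester; exo hydroxyl), via benzoyloxy methyl ester 8 (not isolated)
Conditions: NaOMe (2.5 equiv), MeOH, −20 → 0 °C; then AcOH
Reagents that add atoms: sodium methoxide, [Na+].[O-]C; methanol, CO
Why: Methoxide transesterification in two stages, first at the activated exocyclic imide carbonyl and then at the benzoate (Zemplén-type deacylation), leaves C2, C3 and C6 untouched, and C1, the only centre that could epimerise, becomes sp2 in the next step.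

Step 5
Reactants: 9 methyl (1S,2S,3S,4R)-3-hydroxy-7-oxabicyclo[2.2.1]hept-5-ene-2-carboxylate
Product: 10 methyl (5R,6S)-5,6-dihydroxycyclohexa-1,3-diene-1-carboxylate (cis diol)
Conditions: LiN(SiMe3)2 (3 equiv), THF, −78 → −20 °C; aq. NH4Cl at −78 °C
Reagents that add atoms: none
Why: E1cB bridge opening of a 7-oxanorbornene ester, in which O2 is held as its lithium alkoxide (no leaving group, as in the dianions of the Fráter–Seebach alkylation) so that the C1 enolate can only expel the strained C6–O bridge, giving the C1=C6 bond and freeing O3 without touching the configuration at C2 and C3.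

Step 6
Reactants: 10 methyl (5R,6S)-5,6-dihydroxycyclohexa-1,3-diene-1-carboxylate
Product: 11 methyl (5R,6S)-5-[(tert-butyldimethylsilyl)oxy]-6-hydroxycyclohexa-1,3-diene-1-carboxylate (silyl on O3)
Conditions: TBSCl (1.05 equiv), imidazole (2 equiv), DMF, −20 °C
Reagents that add atoms: tert-butyldimethylsilyl chloride, CC(C)(C)[Si](C)(C)Cl
Why: Regioselective monosilylation of a cyclohexadiene cis-diol at the hydroxyl remote from the ring substituent, since O2–H is crowded by the ester-bearing sp2 carbon and hydrogen-bonded to the ester carbonyl, so the bulky silyl chloride should take O3 at low temperature.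

Step 7
Reactants: 11 methyl (5R,6S)-5-[(tert-butyldimethylsilyl)oxy]-6-hydroxycyclohexa-1,3-diene-1-carboxylate
Product: 12 (1S,6R)-6-[(tert-butyldimethylsilyl)oxy]-2-(hydroxymethyl)cyclohexa-2,4-dien-1-ol
Conditions: i-Bu2AlH (3.5 equiv), CH2Cl2, −78 °C; aq. KNaC4H4O6 (potassium sodium tartrate)
Reagents that add atoms: none
Why: 1,2-Reduction of a conjugated ester to the allylic alcohol with i-Bu2AlH at low temperature, the first equivalent being spent on the free hydroxyl while the silyl ether and the diene are not touched.

Step 8
Reactants: 12 (1S,6R)-6-[(tert-butyldimethylsilyl)oxy]-2-(hydroxymethyl)cyclohexa-2,4-dien-1-ol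
Product: 13 (1R,2R,3R,6S)-3-[(tert-butyldimethylsilyl)oxy]-1-(hydroxymethyl)-7-oxabicyclo[4.1.0]hept-4-en-2-ol (oxirane cis to O2 and O3)
Conditions: VO(acac)2 (5 mol%), t-BuOOH (1.2 equiv, decane), CH2Cl2, 0 °C
Reagents that add atoms: tert-butyl hydroperoxide, CC(C)(C)OO
Why: Hydroxyl-directed vanadium-catalysed epoxidation of an allylic alcohol, in which the peroxovanadium species bound to the ring hydroxyl O2 (pseudoaxial, the silyloxy group pseudoequatorial; O7 can only join in as a chelating second alkoxide on the same side) delivers oxygen to C1=C6 on the face of O2 and so sets C1 and C6, while C4=C5 has no free allylic hydroxyl and stays.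

Step 9
Reactants: 13 (1R,2R,3R,6S)-3-[(tert-butyldimethylsilyl)oxy]-1-(hydroxymethyl)-7-oxabicyclo[4.1.0]hept-4-en-2-ol
Product: 14 [(1S,2R,3R,6S)-2-(benzoyloxy)-3-[(tert-butyldimethylsilyl)oxy]-7-oxabicyclo[4.1.0]hept-4-en-1-yl]methyl benzoate
Conditions: BzCl (3 equiv), pyridine, DMAP (10 mol%), CH2Cl2, 0 °C → rt
Reagents that add atoms: benzoyl chloride, O=C(Cl)c1ccccc1
Why: DMAP-catalysed O-acylation of the primary and the hindered secondary hydroxyl with excess benzoyl chloride under weakly basic conditions that should leave the vinyl oxirane and the silyl ether alone.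

Step 10
Reactants: 14 [(1S,2R,3R,6S)-2-(benzoyloxy)-3-[(tert-butyldimethylsilyl)oxy]-7-oxabicyclo[4.1.0]hept-4-en-1-yl]methyl benzoate
Product: 15 [(1S,2R,3R,6S)-2-(benzoyloxy)-3-hydroxy-7-oxabicyclo[4.1.0]hept-4-en-1-yl]methyl benzoate (target)
Conditions: Bu4NF (1.5 equiv), AcOH (1.5 equiv), THF, 0 °C → rt
Reagents that add atoms: none
Why: Fluoride-mediated desilylation driven by the Si–F bond, buffered with acetic acid so that the freed O3 stays protonated, which should prevent benzoyl migration from O2 to O3 and attack on the oxirane.

**Compound list**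

1 | propiolic acid | C#CC(=O)O | starting material
2 | 2-oxazolidinone | O=C1NCCO1 | starting material
3 | 3-propioloyl-1,3-oxazolidin-2-one | C#CC(=O)N1CCOC1=O | intermediate
4 | benzoic acid | OC(=O)c1ccccc1 | starting material
5 | (E)-3-oxo-3-(2-oxo-1,3-oxazolidin-3-yl)prop-1-en-1-yl benzoate | O=C1OCCN1C(=O)/C=C/OC(=O)c1ccccc1 | intermediate
6 | furan | c1ccoc1 | starting material
7 | (1S,2R,3S,4R)-2-[(2-oxo-1,3-oxazolidin-3-yl)carbonyl]-7-oxabicyclo[2.2.1]hept-5-en-3-yl benzoate, imide endo, benzoate exo | O=C1OCCN1C(=O)[C@H]2[C@H](OC(=O)c3ccccc3)[C@H]4C=C[C@@H]2O4 | intermediate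
8 | methyl (1S,2R,3S,4R)-3-(benzoyloxy)-7-oxabicyclo[2.2.1]hept-5-ene-2-carboxylate, formed and consumed in step 4 | COC(=O)[C@H]1[C@H](OC(=O)c3ccccc3)[C@H]2C=C[C@@H]1O2 | intermediate
9 | methyl (1S,2S,3S,4R)-3-hydroxy-7-oxabicyclo[2.2.1]hept-5-ene-2-carboxylate, ester endo, hydroxyl exo | COC(=O)[C@H]1[C@H](O)[C@H]2C=C[C@@H]1O2 | intermediate
10 | methyl (5R,6S)-5,6-dihydroxycyclohexa-1,3-diene-1-carboxylate, cis diol | COC(=O)C1=CC=C[C@@H](O)[C@H]1O | intermediate
11 | methyl (5R,6S)-5-[(tert-butyldimethylsilyl)oxy]-6-hydroxycyclohexa-1,3-diene-1-carboxylate | COC(=O)C1=CC=C[C@@H](O[Si](C)(C)C(C)(C)C)[C@H]1O | intermediate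
12 | (1S,6R)-6-[(tert-butyldimethylsilyl)oxy]-2-(hydroxymethyl)cyclohexa-2,4-dien-1-ol | OCC1=CC=C[C@@H](O[Si](C)(C)C(C)(C)C)[C@H]1O | intermediate
13 | (1R,2R,3R,6S)-3-[(tert-butyldimethylsilyl)oxy]-1-(hydroxymethyl)-7-oxabicyclo[4.1.0]hept-4-en-2-ol, oxirane cis to O2 and O3 | OC[C@]12O[C@H]1C=C[C@@H](O[Si](C)(C)C(C)(C)C)[C@H]2O | intermediate
14 | [(1S,2R,3R,6S)-2-(benzoyloxy)-3-[(tert-butyldimethylsilyl)oxy]-7-oxabicyclo[4.1.0]hept-4-en-1-yl]methyl benzoate | O=C(OC[C@]12O[C@H]1C=C[C@@H](O[Si](C)(C)C(C)(C)C)[C@H]2OC(=O)c1ccccc1)c1ccccc1 | intermediate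
15 | [(1S,2R,3R,6S)-2-(benzoyloxy)-3-hydroxy-7-oxabicyclo[4.1.0]hept-4-en-1-yl]methyl benzoate (CNP0285759.1) | O=C(OC[C@]12O[C@H]1C=C[C@@H](O)[C@H]2OC(=O)c1ccccc1)c1ccccc1 | target

Total step count: 10. Longest linear sequence: 10 steps (1 → 15); benzoic acid and furan enter along the line.

**Steps most likely to fail**

1. Step 3. The benzoyloxy group slows the cycloaddition, and at the temperature needed for conversion the furan adduct may revert, so that endo selectivity and enantiomeric purity drift. Conjugate Friedel–Crafts-type addition of furan with loss of benzoate may also compete. Fallback: the stereochemistry is taken from a resolution instead of from the catalyst. Setting out again from 5 and 6, an uncatalysed Diels–Alder reaction at about 12 kbar in CH2Cl2 at room temperature (pressure favours the adduct and holds back cycloreversion) should give, after crystallisation from the exo isomer, the racemic endo adduct F1. Preparative chromatography on a chiral stationary phase then delivers 7, where the route is rejoined.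

2. Step 5. Enolisation next to the alkoxide may be too slow, the β-alkoxide ester may fragment by retro-aldol cleavage, or the dienediol may lose water to an aromatic ester during warming or quench. Fallback: O2 is masked before the bridge is opened. From 9, Et3SiOTf and 2,6-lutidine in CH2Cl2 at −78 °C should give the triethylsilyl ether F2. The ordinary monoanion opening with LiN(SiMe3)2 (1.2 equiv) in THF at −78 °C gives the dienol F3 with only O3 free. TBSCl and imidazole in DMF give the bis-silyl ether F4. PPTS in MeOH at 0 °C removes the more labile triethylsilyl group and returns the route at 11. This detour also removes the need for regioselective silylation in step 6.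

3. Step 4. Enolisation at C1 under methoxide may lead to E1cB loss of benzoate from C2 or to premature opening of the bridge before the benzoate is gone. Retro-aldol cleavage of the β-alkoxide ester is a further drain. Fallback: the sequence runs through the carboxylate, whose α-hydrogen is not acidic toward hydroxide. From 7, LiOH and H2O2 in THF/H2O at 0 °C cleave the imide to the benzoyloxy acid F5. Further LiOH at room temperature saponifies the benzoate to the hydroxy acid F6. Me3SiCHN2 in MeOH/toluene at 0 °C esterifies it and returns the route at 9.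

**Further compounds**

F1 | step 3 | racemic endo adduct, equimolar 7 and its mirror image | O=C1OCCN1C(=O)[C@H]2[C@H](OC(=O)c3ccccc3)[C@H]4C=C[C@@H]2O4.O=C1OCCN1C(=O)[C@@H]2[C@@H](OC(=O)c3ccccc3)[C@@H]4C=C[C@H]2O4
F2 | step 5 | methyl (1S,2R,3S,4R)-3-[(triethylsilyl)oxy]-7-oxabicyclo[2.2.1]hept-5-ene-2-carboxylate | COC(=O)[C@H]1[C@H](O[Si](CC)(CC)CC)[C@H]2C=C[C@@H]1O2
F3 | step 5 | methyl (5R,6S)-5-hydroxy-6-[(triethylsilyl)oxy]cyclohexa-1,3-diene-1-carboxylate | COC(=O)C1=CC=C[C@@H](O)[C@H]1O[Si](CC)(CC)CC
F4 | step 5 | methyl (5R,6S)-5-[(tert-butyldimethylsilyl)oxy]-6-[(triethylsilyl)oxy]cyclohexa-1,3-diene-1-carboxylate | COC(=O)C1=CC=C[C@@H](O[Si](C)(C)C(C)(C)C)[C@H]1O[Si](CC)(CC)CC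
F5 | step 4 | (1S,2R,3S,4R)-3-(benzoyloxy)-7-oxabicyclo[2.2.1]hept-5-ene-2-carboxylic acid | OC(=O)[C@H]1[C@H](OC(=O)c3ccccc3)[C@H]2C=C[C@@H]1O2
F6 | step 4 | (1S,2S,3S,4R)-3-hydroxy-7-oxabicyclo[2.2.1]hept-5-ene-2-carboxylic acid | OC(=O)[C@H]1[C@H](O)[C@H]2C=C[C@@H]1O2
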